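**Retrosynthetic overview**
- Feature: C2 and C3 of the dihydrobenzofuran are the two alkene carbons of an E-stilbene joining ring A (the benzo ring) to the syringyl ring. Only the O1–C2 bond and the C3–C9 bond (C9 = the CH2OH carbon) are missing, and C9 can come from carbon monoxide.
- Last disconnection: the C5 styryl arm, by Horner–Wadsworth–Emmons olefination of a C5 aldehyde with a 3,5-bis(silyloxy)benzylphosphonate, then fluoride desilylation. The C9 ester is reduced before this olefination so that no carbanion meets an acidic C3–H.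
- Key disconnection: O1–C2 and C3–C9, by enantioselective Wacker-type oxypalladation–methoxycarbonylation of a 2-hydroxystilbene. This closes the dihydrofuran ring, the only ring formed in the route; the three benzene rings are bought.
- First disconnection: the stilbene, by Heck coupling of 5-iodovanillin (from vanillin) with 3,5-dimethoxy-4-silyloxystyrene (from syringaldehyde).

Key step: step 5

Assumption: the sense of induction of a bis(oxazoline)–palladium catalyst on a 1,2-diarylalkene cannot be assigned in advance. The route is written for the ligand antipode that leads to (2R), to be fixed by a first test run; the ligand meant is Bn-BOXAX, 2,2'-bis(4-benzyl-4,5-dihydrooxazol-2-yl)-1,1'-binaphthyl, with axis and oxazoline centres of like configuration.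

**Route**

Step 1
Reactants: 1 vanillin
Product: 2 5-iodovanillin (4-hydroxy-3-iodo-5-methoxybenzaldehyde)
Conditions: I2, KI, NaHCO3, H2O, 25 °C
Reagents that add atoms: iodine, II
Why: Electrophilic aromatic iodination of the phenoxide, which can only take place at the one free position ortho to the hydroxyl because the para position carries the formyl group.

Step 2
Reactants: 3 syringaldehyde
Product: 4 3,5-dimethoxy-4-(triisopropylsilyloxy)benzaldehyde
Conditions: TIPSCl, imidazole, DMF, 25 to 50 °C
Reagents that add atoms: chlorotriisopropylsilane, CC(C)[Si](Cl)(C(C)C)C(C)C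
Why: Imidazole-promoted silylation of the acidic phenol gives a hindered aryl TIPS ether that should withstand ylide, amine base, benzoquinone and hydride and that later blocks quinone methide formation at the benzylic C2–O1 bond.

Step 3
Reactants: 4 3,5-dimethoxy-4-(triisopropylsilyloxy)benzaldehyde
Product: 5 3,5-dimethoxy-4-(triisopropylsilyloxy)styrene
Conditions: Ph3PCH3Br (1.3 equiv), KOt-Bu (1.2 equiv), THF, 0 °C; then 4, 0 to 25 °C
Reagents that add atoms: methyltriphenylphosphonium bromide, C[P+](c1ccccc1)(c1ccccc1)c1ccccc1.[Br-]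
Why: Wittig methylenation of a non-enolisable aromatic aldehyde with a preformed ylide, so that no free alkoxide remains to attack the aryl silyl ether.

Step 4
Reactants: 2 5-iodovanillin; 5 3,5-dimethoxy-4-(triisopropylsilyloxy)styrene
Product: 6 (E)-4-hydroxy-3-methoxy-5-{2-[3,5-dimethoxy-4-(triisopropylsilyloxy)phenyl]ethenyl}benzaldehyde
Conditions: Pd(OAc)2 (5 mol%), P(o-tol)3 (10 mol%), Et3N (3 equiv), DMF, 90 °C
Reagents that add atoms: none
Why: Mizoroki–Heck coupling, in which zerovalent palladium inserts into the aryl iodide, the styrene inserts at its terminal carbon and syn beta-hydride elimination gives the E-stilbene; ortho-iodophenols are competent partners without protection.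

Step 5
Reactants: 6 (E)-4-hydroxy-3-methoxy-5-{2-[3,5-dimethoxy-4-(triisopropylsilyloxy)phenyl]ethenyl}benzaldehyde
Product: 7 methyl (2R,3R)-2-[3,5-dimethoxy-4-(triisopropylsilyloxy)phenyl]-5-formyl-7-methoxy-2,3-dihydro-1-benzofuran-3-carboxylate (2,3-trans)
Conditions: Pd(OCOCF3)2 (10 mol%), Bn-BOXAX (20 mol%, the enantiomer that leads to 2R), p-benzoquinone (4 equiv), CO (10 bar), MeOH/CH2Cl2 1:4, 25 °C
Reagents that add atoms: carbon monoxide, [C-]#[O+]; methanol, CO
Why: Proposed new method: the bis(oxazoline)-bound cationic divalent palladium binds the stilbene alkene of 6, the ring A phenol adds to the syringyl-bearing carbon (C2) anti to the metal, and the C3–palladium bond so formed takes up CO and is cleaved by methanol to the methyl ester, after which benzoquinone returns zerovalent palladium to the divalent state. The closest known reactions are the enantioselective Wacker-type cyclisation–methoxycarbonylation of alkenyl phenols under this same catalyst system and the divalent-palladium oxidative cyclisation of 2-hydroxystilbenes to 2-arylbenzofurans, the latter showing that this oxypalladation operates on the substrate class; what is new is the interception of its alkylpalladium intermediate by CO. The dihydrofuran ring closes in a 5-endo-trig mode through O1–C2 bond formation, the only ring size the tether allows (attack at C3 would be 4-exo) and the regiochemistry favoured by the electron-rich syringyl ring. C2 is set by the chiral ligand, which decides the alkene face held by palladium during the anti attack of oxygen, and C3 follows from C2 because anti oxypalladation of the E alkene places palladium trans to the syringyl group and CO insertion goes with retention, the trans ester also being the thermodynamic isomer at this epimerisable centre. The selectivity required is CO insertion ahead of syn beta-hydride elimination of the C2 hydrogen (the path to the achiral benzofuran), for which the CO pressure, the eta-3 benzyl stabilisation of the C3–palladium species by ring A and the electron-poor trifluoroacetate complex are relied on, while the TIPS ether keeps the syringyl oxygen out of quinone methide and benzoquinone chemistry.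

Step 6
Reactants: 7 methyl (2R,3R)-2-[3,5-dimethoxy-4-(triisopropylsilyloxy)phenyl]-5-formyl-7-methoxy-2,3-dihydro-1-benzofuran-3-carboxylate
Product: 8 {(2R,3S)-2-[3,5-dimethoxy-4-(triisopropylsilyloxy)phenyl]-3-(hydroxymethyl)-7-methoxy-2,3-dihydro-1-benzofuran-5-yl}methanol
Conditions: i-Bu2AlH (5 equiv), CH2Cl2, −78 to 0 °C; aq. potassium sodium tartrate
Reagents that add atoms: none
Why: Hydride reduction with i-Bu2AlH takes the ester to the C9 alcohol and the aldehyde to the benzylic alcohol under non-basic conditions, so the trans C2/C3 relationship is carried through unchanged (the descriptor at C3 changes only because the priorities change) and the aryl silyl ether is untouched.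

Step 7
Reactants: 8 {(2R,3S)-2-[3,5-dimethoxy-4-(triisopropylsilyloxy)phenyl]-3-(hydroxymethyl)-7-methoxy-2,3-dihydro-1-benzofuran-5-yl}methanol
Product: 9 (2R,3S)-2-[3,5-dimethoxy-4-(triisopropylsilyloxy)phenyl]-3-(hydroxymethyl)-7-methoxy-2,3-dihydro-1-benzofuran-5-carbaldehyde
Conditions: MnO2 (15 equiv), CH2Cl2, 25 °C
Reagents that add atoms: none
Why: Chemoselective MnO2 oxidation, which converts only the benzylic alcohol on ring A (activated by the para oxygen O1) into the aldehyde and leaves the non-benzylic C9 alcohol alone.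

Step 8
Reactants: 10 methyl 3,5-dihydroxybenzoate
Product: 11 methyl 3,5-bis(triisopropylsilyloxy)benzoate
Conditions: TIPSCl (2.4 equiv), imidazole, DMF, 25 °C
Reagents that add atoms: chlorotriisopropylsilane, CC(C)[Si](Cl)(C(C)C)C(C)C
Why: Imidazole-promoted silylation of both unhindered phenols gives base-stable aryl TIPS ethers that come off with fluoride at the end together with the syringyl one.

Step 9
Reactants: 11 methyl 3,5-bis(triisopropylsilyloxy)benzoate
Product: 12 [3,5-bis(triisopropylsilyloxy)phenyl]methanol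
Conditions: i-Bu2AlH (2.5 equiv), CH2Cl2, −78 to 0 °C; aq. potassium sodium tartrate
Reagents that add atoms: none
Why: Ester reduction by i-Bu2AlH to the benzylic alcohol in the absence of any alkoxide nucleophile, so the aryl silyl ethers are kept.

Step 10
Reactants: 12 [3,5-bis(triisopropylsilyloxy)phenyl]methanol
Product: 13 1-(bromomethyl)-3,5-bis(triisopropylsilyloxy)benzene
Conditions: CBr4, PPh3, CH2Cl2, 0 °C
Reagents that add atoms: carbon tetrabromide, BrC(Br)(Br)Br
Why: Appel bromination converts the primary benzylic alcohol into the bromide under neutral conditions that do not touch silyl ethers.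

Step 11
Reactants: 13 1-(bromomethyl)-3,5-bis(triisopropylsilyloxy)benzene
Product: 14 diethyl [3,5-bis(triisopropylsilyloxy)benzyl]phosphonate
Conditions: P(OEt)3 (neat), 130 °C
Reagents that add atoms: triethyl phosphite, CCOP(OCC)OCC
Why: Michaelis–Arbuzov reaction, in which the phosphite displaces the benzylic bromide and the phosphonium salt loses bromoethane to give the phosphonate.

Step 12
Reactants: 9 (2R,3S)-2-[3,5-dimethoxy-4-(triisopropylsilyloxy)phenyl]-3-(hydroxymethyl)-7-methoxy-2,3-dihydro-1-benzofuran-5-carbaldehyde; 14 diethyl [3,5-bis(triisopropylsilyloxy)benzyl]phosphonate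
Product: 16 {(2R,3S)-5-[(E)-2-[3,5-bis(triisopropylsilyloxy)phenyl]ethenyl]-2-[3,5-dimethoxy-4-(triisopropylsilyloxy)phenyl]-7-methoxy-2,3-dihydro-1-benzofuran-3-yl}methanol, via phosphonate carbanion sodium salt 15 (not isolated)
Conditions: 14 (2.5 equiv), NaN(SiMe3)2 (2.4 equiv), THF, −78 °C; then 9, −78 to 25 °C; aq. NH4Cl
Reagents that add atoms: none
Why: Horner–Wadsworth–Emmons olefination, in which the benzylic phosphonate carbanion adds to the aromatic aldehyde and loses diethyl phosphate under thermodynamic control to give the E-stilbene; the excess carbanion covers the equivalent taken by the free C9 hydroxyl, and neither C2–H nor C3–H is acidic now that the ester is gone.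

Step 13
Reactants: 16 {(2R,3S)-5-[(E)-2-[3,5-bis(triisopropylsilyloxy)phenyl]ethenyl]-2-[3,5-dimethoxy-4-(triisopropylsilyloxy)phenyl]-7-methoxy-2,3-dihydro-1-benzofuran-3-yl}methanol
Product: 17 gnetucleistol F, 5-[(E)-2-[(2R,3S)-2-(4-hydroxy-3,5-dimethoxyphenyl)-3-(hydroxymethyl)-7-methoxy-2,3-dihydro-1-benzofuran-5-yl]ethenyl]benzene-1,3-diol
Conditions: Bu4NF (4 equiv), AcOH (4 equiv), THF, 0 to 25 °C, under argon
Reagents that add atoms: none
Why: Fluoride cleavage of the three aryl silyl ethers driven by Si–F bond formation, with acetic acid buffering the phenoxides so that the syringyl phenoxide cannot expel O1 from C2 through a quinone methide and both stereocentres stay as set.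

**Compound list**

1 | vanillin | COc1cc(C=O)ccc1O | starting material
2 | 5-iodovanillin | COc1cc(C=O)cc(I)c1O | intermediate
3 | syringaldehyde | COc1cc(C=O)cc(OC)c1O | starting material
4 | 3,5-dimethoxy-4-(triisopropylsilyloxy)benzaldehyde | COc1cc(C=O)cc(OC)c1O[Si](C(C)C)(C(C)C)C(C)C | intermediate
5 | 3,5-dimethoxy-4-(triisopropylsilyloxy)styrene | C=Cc1cc(OC)c(O[Si](C(C)C)(C(C)C)C(C)C)c(OC)c1 | intermediate
6 | (E)-4-hydroxy-3-methoxy-5-{2-[3,5-dimethoxy-4-(triisopropylsilyloxy)phenyl]ethenyl}benzaldehyde | COc1cc(/C=C/c2cc(C=O)cc(OC)c2O)cc(OC)c1O[Si](C(C)C)(C(C)C)C(C)C | intermediate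
7 | methyl (2R,3R)-2-[3,5-dimethoxy-4-(triisopropylsilyloxy)phenyl]-5-formyl-7-methoxy-2,3-dihydro-1-benzofuran-3-carboxylate (trans) | COc1cc([C@@H]2Oc3c(OC)cc(C=O)cc3[C@H]2C(=O)OC)cc(OC)c1O[Si](C(C)C)(C(C)C)C(C)C | intermediate
8 | {(2R,3S)-2-[3,5-dimethoxy-4-(triisopropylsilyloxy)phenyl]-3-(hydroxymethyl)-7-methoxy-2,3-dihydro-1-benzofuran-5-yl}methanol | COc1cc([C@@H]2Oc3c(OC)cc(CO)cc3[C@H]2CO)cc(OC)c1O[Si](C(C)C)(C(C)C)C(C)C | intermediate
9 | (2R,3S)-2-[3,5-dimethoxy-4-(triisopropylsilyloxy)phenyl]-3-(hydroxymethyl)-7-methoxy-2,3-dihydro-1-benzofuran-5-carbaldehyde | COc1cc([C@@H]2Oc3c(OC)cc(C=O)cc3[C@H]2CO)cc(OC)c1O[Si](C(C)C)(C(C)C)C(C)C | intermediate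
10 | methyl 3,5-dihydroxybenzoate | COC(=O)c1cc(O)cc(O)c1 | starting material
11 | methyl 3,5-bis(triisopropylsilyloxy)benzoate | COC(=O)c1cc(O[Si](C(C)C)(C(C)C)C(C)C)cc(O[Si](C(C)C)(C(C)C)C(C)C)c1 | intermediate
12 | [3,5-bis(triisopropylsilyloxy)phenyl]methanol | OCc1cc(O[Si](C(C)C)(C(C)C)C(C)C)cc(O[Si](C(C)C)(C(C)C)C(C)C)c1 | intermediate
13 | 1-(bromomethyl)-3,5-bis(triisopropylsilyloxy)benzene | BrCc1cc(O[Si](C(C)C)(C(C)C)C(C)C)cc(O[Si](C(C)C)(C(C)C)C(C)C)c1 | intermediate
14 | diethyl [3,5-bis(triisopropylsilyloxy)benzyl]phosphonate | CCOP(=O)(OCC)Cc1cc(O[Si](C(C)C)(C(C)C)C(C)C)cc(O[Si](C(C)C)(C(C)C)C(C)C)c1 | intermediate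
15 | sodium salt of the carbanion of 14 (formed in the flask, not isolated) | CCOP(=O)(OCC)[CH-]c1cc(O[Si](C(C)C)(C(C)C)C(C)C)cc(O[Si](C(C)C)(C(C)C)C(C)C)c1.[Na+] | intermediate
16 | {(2R,3S)-5-[(E)-2-[3,5-bis(triisopropylsilyloxy)phenyl]ethenyl]-2-[3,5-dimethoxy-4-(triisopropylsilyloxy)phenyl]-7-methoxy-2,3-dihydro-1-benzofuran-3-yl}methanol | COc1cc([C@@H]2Oc3c(OC)cc(/C=C/c4cc(O[Si](C(C)C)(C(C)C)C(C)C)cc(O[Si](C(C)C)(C(C)C)C(C)C)c4)cc3[C@H]2CO)cc(OC)c1O[Si](C(C)C)(C(C)C)C(C)C | intermediate
17 | gnetucleistol F, (2R,3S) | COc1cc([C@@H]2Oc3c(OC)cc(/C=C/c4cc(O)cc(O)c4)cc3[C@H]2CO)cc(OC)c1O | target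

**Step count**

Total: 13 steps. Longest linear sequence: 8 steps (steps 2, 3, 4, 5, 6, 7, 12, 13, from syringaldehyde).

**Steps most likely to fail**

1. Step 5 (proposed new method). What may go wrong:
- beta-hydride elimination of the C3–palladium intermediate outrunning CO insertion, which erases both stereocentres;
- weak facial discrimination of a 1,2-diarylalkene by the ligand;
- CO saturating the metal and suppressing alkene binding;
- carbonylation at the phenol oxygen ahead of oxypalladation;
- reversible addition of methanol to the formyl group, which a mildly acidic aqueous work-up would undo.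

Fallback by known chemistry, setting out from 4 (with 2 as partner) and coming back at 7. Reduction of 4 with NaBH4 in MeOH/THF at 0 °C should give [3,5-dimethoxy-4-(triisopropylsilyloxy)phenyl]methanol F1. Mitsunobu etherification of the phenol of 2 with F1 (PPh3, DIAD, THF) should give 4-{[3,5-dimethoxy-4-(triisopropylsilyloxy)phenyl]methoxy}-3-iodo-5-methoxybenzaldehyde F2. Palladium-catalysed coupling of this aryl iodide with methyl diazoacetate (Pd(PPh3)4, Ag2CO3, Et3N, toluene, 25 °C) should give methyl 2-diazo-2-(2-{[3,5-dimethoxy-4-(triisopropylsilyloxy)phenyl]methoxy}-5-formyl-3-methoxyphenyl)acetate F3. Intramolecular carbenoid C–H insertion into the ether-activated benzylic CH2 with dirhodium tetrakis[N-phthaloyl-tert-leucinate], Rh2(S-PTTL)4 or its antipode, in toluene at −60 °C is expected to give the cis ester, methyl (2R,3S)-2-[3,5-dimethoxy-4-(triisopropylsilyloxy)phenyl]-5-formyl-7-methoxy-2,3-dihydro-1-benzofuran-3-carboxylate F4. Epimerisation at C3 alone (catalytic NaOMe in MeOH/THF at 0 °C, or DBU in toluene) should then give the trans ester 7.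

2. Step 4. What may go wrong: deactivation of the catalyst by the ortho phenoxide with slow oxidative addition, or loss of the silyl group on prolonged heating in amine/DMF.

Fallback, setting out from 5 and coming back at 6. Cross-metathesis of 5 with vinylboronic acid pinacol ester using the second-generation Grubbs catalyst RuCl2(=CHPh)(PCy3)(H2IMes) in CH2Cl2 at 40 °C should give (E)-2-{2-[3,5-dimethoxy-4-(triisopropylsilyloxy)phenyl]ethenyl}-4,4,5,5-tetramethyl-1,3,2-dioxaborolane F5. Suzuki–Miyaura coupling of F5 with unprotected 2 (PdCl2(dppf), K3PO4, dioxane/H2O, 60 °C) should give 6 with the alkene geometry fixed by the boronate.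

3. Step 12. What may go wrong: sluggish or incomplete olefination of the electron-rich aldehyde in the presence of the C9 alkoxide, erosion of E selectivity, or silyl transfer to that alkoxide.

Fallback, setting out from 9 and coming back at 16. Wittig methylenation of 9 (Ph3PCH3Br, KOt-Bu, 2.5 equiv of ylide, THF) should give {(2R,3S)-2-[3,5-dimethoxy-4-(triisopropylsilyloxy)phenyl]-5-ethenyl-7-methoxy-2,3-dihydro-1-benzofuran-3-yl}methanol F6. Silylation of commercial 5-bromoresorcinol (Oc1cc(O)cc(Br)c1) with TIPSCl and imidazole gives 1-bromo-3,5-bis(triisopropylsilyloxy)benzene F7. Heck coupling of F6 with F7 (Pd2(dba)3, P(t-Bu)3, Cy2NMe, dioxane, 60 °C) should give the E-stilbene 16.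

**Further compounds**

F1 | step 5 | [3,5-dimethoxy-4-(triisopropylsilyloxy)phenyl]methanol | OCc1cc(OC)c(O[Si](C(C)C)(C(C)C)C(C)C)c(OC)c1
F2 | step 5 | 4-{[3,5-dimethoxy-4-(triisopropylsilyloxy)phenyl]methoxy}-3-iodo-5-methoxybenzaldehyde | COc1cc(C=O)cc(I)c1OCc1cc(OC)c(O[Si](C(C)C)(C(C)C)C(C)C)c(OC)c1
F3 | step 5 | methyl 2-diazo-2-(2-{[3,5-dimethoxy-4-(triisopropylsilyloxy)phenyl]methoxy}-5-formyl-3-methoxyphenyl)acetate | COC(=O)C(=[N+]=[N-])c1cc(C=O)cc(OC)c1OCc1cc(OC)c(O[Si](C(C)C)(C(C)C)C(C)C)c(OC)c1
F4 | step 5 | methyl (2R,3S)-2-[3,5-dimethoxy-4-(triisopropylsilyloxy)phenyl]-5-formyl-7-methoxy-2,3-dihydro-1-benzofuran-3-carboxylate (cis) | COc1cc([C@@H]2Oc3c(OC)cc(C=O)cc3[C@@H]2C(=O)OC)cc(OC)c1O[Si](C(C)C)(C(C)C)C(C)C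
F5 | step 4 | (E)-2-{2-[3,5-dimethoxy-4-(triisopropylsilyloxy)phenyl]ethenyl}-4,4,5,5-tetramethyl-1,3,2-dioxaborolane | COc1cc(/C=C/B2OC(C)(C)C(C)(C)O2)cc(OC)c1O[Si](C(C)C)(C(C)C)C(C)C
F6 | step 12 | {(2R,3S)-2-[3,5-dimethoxy-4-(triisopropylsilyloxy)phenyl]-5-ethenyl-7-methoxy-2,3-dihydro-1-benzofuran-3-yl}methanol | COc1cc([C@@H]2Oc3c(OC)cc(C=C)cc3[C@H]2CO)cc(OC)c1O[Si](C(C)C)(C(C)C)C(C)C
F7 | step 12 | 1-bromo-3,5-bis(triisopropylsilyloxy)benzene | Brc1cc(O[Si](C(C)C)(C(C)C)C(C)C)cc(O[Si](C(C)C)(C(C)C)C(C)C)c1
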